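**Retrosynthetic overview**

1. Numbering: C1 (CH3-bearing fusion carbon), C2, C3, C4 (isopropyl), C5 (fusion carbinol), C6, C7, C8 (methyl carbinol), C9 (ester carbon), C10. The cyclopentane is C1–C5; the seven-membered ring is C1, C10, C9, C8, C7, C6, C5.
2. Late stage: C9 ester ⇐ 5,8,9-triol ⇐ 8,9-epoxide on the face of the C5 hydroxyl, opened by water at C8 ⇐ 8,9-alkene; isopropyl ⇐ isopropenyl.
3. Key disconnection: the tertiary C5 hydroxyl, the C4–C5 bond and the isopropenyl group on C4 of the cyclopentane are the pattern left by a carbonyl-ene reaction. Cutting C4–C5 gives a cyclohept-4-enone (C5 ketone, 8,9-alkene) that carries CH3 and a 4-methylpent-3-enyl chain on C1.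
4. Seven-membered ring ⇐ Claisen ring expansion of a 2-methylidene-5-isopropenyl oxolane ⇐ α,α-dialkylated γ-isopropenyl butyrolactone. The C1 quaternary centre ⇐ two enolate alkylations steered by the γ-centre, which comes from L-glutamic acid.
5. Order of rings: oxolanone template (step 1) → seven-membered carbocycle (step 9) → cyclopentane (step 10).

Key step: step 10

**Route**

Step 1
Reactants: 1 L-glutamic acid
Product: 2 (2S)-5-oxooxolane-2-carboxylic acid
Conditions: NaNO2, aq. HCl, 0 °C → rt
Reagents that add atoms: none
Why: Diazotisation of the α-amino acid is followed by loss of N2 with participation of the α-carboxylate and reopening of the α-lactone by the side-chain carboxyl (double inversion), so the γ-lactone forms with net retention and the centre stays S.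

Step 2
Reactants: 2 (2S)-5-oxooxolane-2-carboxylic acid
Product: 3 (2S)-5-oxooxolane-2-carbonyl chloride
Conditions: (COCl)2, DMF (cat.), CH2Cl2, 0 °C → rt
Reagents that add atoms: oxalyl chloride, O=C(Cl)C(=O)Cl
Why: Acid chloride formation through the chloroiminium (Vilsmeier-type) species is mild and non-basic, so the lactone and the oxygen-bearing stereocentre should be unaffected.

Step 3
Reactants: 3 (2S)-5-oxooxolane-2-carbonyl chloride
Product: 4 (5S)-5-acetyloxolan-2-one
Conditions: Me2CuLi (MeLi, CuI), Et2O, −78 °C; aq. NH4Cl
Reagents that add atoms: lithium dimethylcuprate, [Li+].C[Cu-]C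
Why: Acylation of a lithium dialkylcuprate by an acid chloride (cuprate ketone synthesis) stops at the ketone at −78 °C and does not attack the lactone, and the cold quench should spare the enolisable centre next to the new ketone.

Step 4
Reactants: 4 (5S)-5-acetyloxolan-2-one
Product: 5 (5S)-5-(prop-1-en-2-yl)oxolan-2-one
Conditions: Zn, CH2Br2, TiCl4, THF/CH2Cl2, 0 °C → rt
Reagents that add atoms: dibromomethane, BrCBr
Why: Takai–Lombardo methylenation is non-basic and selective for ketones over lactones, so acetyl becomes isopropenyl without epimerising the adjacent centre.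

Step 5
Reactants: 5 (5S)-5-(prop-1-en-2-yl)oxolan-2-one; 6 iodomethane
Product: 8 (5S)-3-methyl-5-(prop-1-en-2-yl)oxolan-2-one (mixture of C3 epimers), via lithium enolate 7 (not isolated)
Conditions: LiN(iPr)2, THF, −78 °C; MeI, −78 °C
Reagents that add atoms: iodomethane (6), CI
Why: Kinetic lactone enolate alkylation with the most reactive electrophile should stop at monomethylation when a slight deficit of base is used, and the C3 configuration formed is of no consequence because step 7 passes through the planar enolate again.

Step 6
Reactants: 9 5-bromo-2-methylpent-2-ene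
Product: 10 5-iodo-2-methylpent-2-ene
Conditions: NaI, acetone, reflux
Reagents that add atoms: sodium iodide, [Na+].[I-]
Why: Finkelstein halide exchange, driven by precipitation of NaBr, gives the more reactive primary iodide needed to alkylate a fully substituted enolate.

Step 7
Reactants: 8 (5S)-3-methyl-5-(prop-1-en-2-yl)oxolan-2-one; 10 5-iodo-2-methylpent-2-ene
Product: 12 (3R,5S)-3-methyl-3-(4-methylpent-3-en-1-yl)-5-(prop-1-en-2-yl)oxolan-2-one, via lithium enolate 11 (not isolated)
Conditions: LiN(iPr)2, THF, −78 °C; 10, DMPU, −78 → −30 °C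
Reagents that add atoms: 5-iodo-2-methylpent-2-ene (10), CC(C)=CCCI
Why: Enolate alkylation of the α-methyl lactone should occur on the ring face anti to the C5 isopropenyl group (1,3-induction across the five-membered ring), which sets the quaternary C3 centre (the future C1) with the homoprenyl chain trans and the methyl cis to isopropenyl, the minor epimer being removable by chromatography.

Step 8
Reactants: 12 (3R,5S)-3-methyl-3-(4-methylpent-3-en-1-yl)-5-(prop-1-en-2-yl)oxolan-2-one
Product: 13 (3R,5S)-3-methyl-2-methylidene-3-(4-methylpent-3-en-1-yl)-5-(prop-1-en-2-yl)oxolane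
Conditions: Cp2TiMe2, toluene, 70 °C, dark; filtration through basic alumina
Reagents that add atoms: dimethyltitanocene, C[Ti](C)(C1C=CC=C1)C1C=CC=C1
Why: Petasis methylenation turns the lactone carbonyl into the exocyclic enol ether under non-acidic conditions and leaves the unstrained alkenes alone, and because C3 is quaternary the enol ether cannot isomerise into the ring.

Step 9
Reactants: 13 (3R,5S)-3-methyl-2-methylidene-3-(4-methylpent-3-en-1-yl)-5-(prop-1-en-2-yl)oxolane
Product: 14 (2R)-2,5-dimethyl-2-(4-methylpent-3-en-1-yl)cyclohept-4-en-1-one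
Conditions: toluene, base-washed sealed tube, 180 °C
Reagents that add atoms: none
Why: The allyl vinyl ether unit CH2=C–O–CH–C(CH3)=CH2 should undergo a Claisen rearrangement through a boat-like transition state that joins the two terminal CH2 carbons and breaks the O–C5 bond, turning the oxolane into the cyclohept-4-enone with a necessarily cis ring alkene, while the quaternary centre is a spectator and the C5 centre, its task done, disappears.

Step 10
Reactants: 14 (2R)-2,5-dimethyl-2-(4-methylpent-3-en-1-yl)cyclohept-4-en-1-one
Product: 15 (3R,3aS,8aR)-6,8a-dimethyl-3-(prop-1-en-2-yl)-2,3,4,5,8,8a-hexahydro-1H-azulen-3a-ol (overview numbering: 8,9-alkene; 1-CH3, 5-OH and 4-isopropenyl all cis)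
Conditions: Me2AlCl (1.2 equiv), CH2Cl2, −78 → −20 °C; H2O
Reagents that add atoms: none
Why: Me2AlCl binds the C5 ketone oxygen, the trisubstituted alkene of the side chain adds through its less substituted carbon C4 to C5 while a hydrogen of an allylic methyl group passes to oxygen through a six-membered transition state, and the aluminium alkoxide then loses methane, which removes the proton that could reopen cationic pathways. This is a Lewis-acid-promoted intramolecular type 1 carbonyl-ene reaction, well known for alkenyl aldehydes and documented, though less often, for ketones. The cyclopentane C1–C2–C3–C4–C5 closes in 5-exo mode, with the carbonyl oxygen and the CMe2 terminus both left outside the new ring. C5 is controlled by the tether: the three-atom chain on C1 can reach only the carbonyl face on its own side, because the other approach would need a transoid C10–C1–C5–C6 torsion inside the seven-membered ring, so the fusion is cis and the hydroxyl is cis to the C1 methyl. C4 is controlled by the ene geometry: oxygen and the hydrogen-donating isopropylidene unit must lie syn about the forming C4–C5 bond, so isopropenyl ends up cis to the hydroxyl. The step needs site selectivity between two trisubstituted alkenes and proton transfer in preference to chloride capture or shifts; the ring alkene could only close a four-membered ring onto C5, and about one equivalent of Me2AlCl at low temperature keeps the alkoxide basic enough to accept the proton.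

Step 11
Reactants: 15 (3R,3aS,8aR)-6,8a-dimethyl-3-(prop-1-en-2-yl)-2,3,4,5,8,8a-hexahydro-1H-azulen-3a-ol
Product: 16 (3R,3aS,8aR)-6,8a-dimethyl-3-(propan-2-yl)-2,3,4,5,8,8a-hexahydro-1H-azulen-3a-ol
Conditions: H2 (1 atm), RhCl(PPh3)3 (cat.), benzene, rt
Reagents that add atoms: none
Why: Homogeneous hydrogenation with RhCl(PPh3)3 reduces the 1,1-disubstituted isopropenyl alkene much faster than the trisubstituted ring alkene, and no stereocentre is created.

Step 12
Reactants: 16 (3R,3aS,8aR)-6,8a-dimethyl-3-(propan-2-yl)-2,3,4,5,8,8a-hexahydro-1H-azulen-3a-ol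
Product: 17 8,9-epoxide of 16 on the face of the C5 hydroxyl (overview numbering; C8 S, C9 R)
Conditions: VO(acac)2 (cat.), t-BuOOH, CH2Cl2, 0 °C → rt
Reagents that add atoms: tert-butyl hydroperoxide, CC(C)(C)OO
Why: In this hydroxyl-directed epoxidation the vanadium alkoxide of the C5 hydroxyl should deliver the peroxide oxygen across the seven-membered ring to the alkene face on its own side (also the convex face of the cis-fused bicycle), setting C8 and C9, and the resulting syn epoxide cannot be opened by the C5 hydroxyl because backside approach is geometrically impossible.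

Step 13
Reactants: 17 8,9-epoxide of 16
Product: 18 5,8,9-triol (overview numbering; C1 R, C4 R, C5 S, C8 R, C9 R; 9-OH cis and 8-OH trans to the 5-OH)
Conditions: HClO4 (cat.), THF/H2O (3:1), 0 °C
Reagents that add atoms: water, O
Why: In acid-catalysed epoxide hydrolysis water should attack the protonated epoxide at the tertiary C8, which carries more of the positive charge, with inversion, giving the trans-8,9-diol with the C8 hydroxyl on the face opposite to the C5 hydroxyl.

Step 14
Reactants: 18 5,8,9-triol; 19 4-methoxybenzoyl chloride
Product: 20 CNP0244624.1, the 9-(4-methoxybenzoate) of triol 18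
Conditions: pyridine, DMAP (cat.), CH2Cl2, 0 °C → rt
Reagents that add atoms: 4-methoxybenzoyl chloride (19), COc1ccc(C(=O)Cl)cc1
Why: DMAP-catalysed acylation should take place only at the single secondary hydroxyl (C9), because the C5 and C8 hydroxyls are tertiary and hindered, and no stereocentre is touched.

**Compound list**

1 | L-glutamic acid | N[C@@H](CCC(=O)O)C(=O)O | starting material
2 | (2S)-5-oxooxolane-2-carboxylic acid | O=C1CC[C@@H](C(=O)O)O1 | intermediate
3 | (2S)-5-oxooxolane-2-carbonyl chloride | O=C1CC[C@@H](C(=O)Cl)O1 | intermediate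
4 | (5S)-5-acetyloxolan-2-one | CC(=O)[C@@H]1CCC(=O)O1 | intermediate
5 | (5S)-5-(prop-1-en-2-yl)oxolan-2-one | CC(=C)[C@@H]1CCC(=O)O1 | intermediate
6 | iodomethane | CI | starting material
7 | lithium enolate of 5 | [Li+].[O-]C1=CC[C@@H](C(C)=C)O1 | intermediate (not isolated)
8 | (5S)-3-methyl-5-(prop-1-en-2-yl)oxolan-2-one, mixture of C3 epimers | CC1C[C@@H](C(C)=C)OC1=O | intermediate
9 | 5-bromo-2-methylpent-2-ene | CC(C)=CCCBr | starting material
10 | 5-iodo-2-methylpent-2-ene | CC(C)=CCCI | intermediate
11 | lithium enolate of 8 | [Li+].[O-]C1=C(C)C[C@@H](C(C)=C)O1 | intermediate (not isolated)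
12 | (3R,5S)-3-methyl-3-(4-methylpent-3-en-1-yl)-5-(prop-1-en-2-yl)oxolan-2-one | C[C@@]1(CCC=C(C)C)C[C@@H](C(C)=C)OC1=O | intermediate
13 | (3R,5S)-3-methyl-2-methylidene-3-(4-methylpent-3-en-1-yl)-5-(prop-1-en-2-yl)oxolane | C[C@@]1(CCC=C(C)C)C[C@@H](C(C)=C)OC1=C | intermediate
14 | (2R)-2,5-dimethyl-2-(4-methylpent-3-en-1-yl)cyclohept-4-en-1-one | CC1=CC[C@@](C)(CCC=C(C)C)C(=O)CC1 | intermediate
15 | (3R,3aS,8aR)-6,8a-dimethyl-3-(prop-1-en-2-yl)-2,3,4,5,8,8a-hexahydro-1H-azulen-3a-ol | CC1=CC[C@@]2(C)CC[C@H](C(C)=C)[C@@]2(O)CC1 | intermediate
16 | (3R,3aS,8aR)-6,8a-dimethyl-3-(propan-2-yl)-2,3,4,5,8,8a-hexahydro-1H-azulen-3a-ol | CC1=CC[C@@]2(C)CC[C@H](C(C)C)[C@@]2(O)CC1 | intermediate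
17 | 8,9-epoxide of 16, oxygen on the face of the 5-OH (C8 S, C9 R) | O1[C@@H]2C[C@@]3(C)CC[C@H](C(C)C)[C@@]3(O)CC[C@]12C | intermediate
18 | 5,8,9-triol (C1 R, C4 R, C5 S, C8 R, C9 R) | O[C@@H]1C[C@@]2(C)CC[C@H](C(C)C)[C@@]2(O)CC[C@@]1(C)O | intermediate
19 | 4-methoxybenzoyl chloride | COc1ccc(C(=O)Cl)cc1 | starting material
20 | CNP0244624.1, 9-(4-methoxybenzoate) of triol 18 | COc1ccc(C(=O)O[C@@H]2C[C@@]3(C)CC[C@H](C(C)C)[C@@]3(O)CC[C@@]2(C)O)cc1 | target

**Step count**

Total steps: 14. Longest linear sequence: 13 steps (steps 1–5 and 7–14, from L-glutamic acid); step 6 is a one-step side branch.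

**Steps most likely to fail**

1. Step 10 (carbonyl-ene cyclisation). The aluminium-bound intermediate may behave as a zwitterion and collapse by chloride capture, by 1,2-hydride and alkyl shifts back to a ketone, or by loss of the tertiary oxygen. Alternatively the hindered C5 ketone may stay unreactive until methyl transfer from aluminium competes. The fallback sets out from 14 and runs the closure deliberately as a Prins cyclisation with halide capture (TiCl4, CH2Cl2, −78 °C). The titanium alkoxide hands chloride to the adjacent cationic carbon, which should keep oxygen and the C4 side chain cis, and gives the cis-fused 4-(2-chloropropan-2-yl) dauc-8-en-5-ol F1. Radical dechlorination of the tertiary chloride (Bu3SnH, AIBN, toluene, 80 °C) then gives the isopropyl compound. The sequence comes back to the route at 16, and step 11 is no longer needed.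

2. Step 13 (epoxide hydrolysis). Ionisation at C8 may run ahead of water attack. That would allow capture of C8 by the C5 hydroxyl on its own face (a 5,8-ether), proton loss to allylic alcohols, hydride shift to a C9 ketone, or loss of the inversion at C8. The fallback sets out from 17 and forms the C8–O bond by a radical instead of an ionic process. Diethylaluminium 2,2,6,6-tetramethylpiperidide (toluene, 0 °C) isomerises the epoxide by syn elimination of a C8-methyl hydrogen to the 8-methylidene 5,9-diol F2, with the C9 oxygen unchanged. Acylation of the secondary allylic hydroxyl with 19 (pyridine, DMAP, CH2Cl2) gives the 8-methylidene 9-(4-methoxybenzoate) F3. Mukaiyama hydration (Co(acac)2 cat., PhSiH3, O2, THF, rt; then aq. Na2S2O3) places the hydroxyl on C8 in the Markovnikov sense through a tertiary radical, which should be oxygenated on the face away from the neighbouring aroyloxy group. The sequence comes back to the route at 20.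

3. Step 7 (quaternary centre by alkylation). The flat isopropenyl group may shield one enolate face too weakly, so that both C3 epimers form, or the hindered enolate may eliminate the homoallylic iodide instead of substituting it. The fallback sets out from 4 and enlarges the controlling group before the alkylations.
   - MeMgBr (THF, −78 °C) adds to the ketone to give (5S)-5-(2-hydroxypropan-2-yl)oxolan-2-one F4.
   - Et3SiOTf and 2,6-lutidine (CH2Cl2, 0 °C) give the triethylsilyl ether F5.
   - LiN(iPr)2 then 6 gives, through the lithium enolate of the silyl ether lactone F6, the 3-methyl lactone F7.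
   - LiN(iPr)2 then 10 with DMPU gives, through the lithium enolate of the 3-methyl silyl ether lactone F8, the dialkylated silyl ether lactone F9. The homoprenyl chain should enter anti to the tert-alkyl silyl ether group, which is a much larger shield than isopropenyl.
   - HF·pyridine (THF, 0 °C) frees the dialkylated hydroxy lactone F10.
   - Dehydration with the Burgess reagent (toluene, 60 °C) removes a methyl hydrogen and restores the isopropenyl group.
   
   The sequence comes back to the route at 12.

**Further compounds**

F1 | step 10 | cis-fused 4-(2-chloropropan-2-yl)-1,8-dimethyl dauc-8-en-5-ol (overview numbering; 1-CH3, 5-OH and the C4 side chain cis) | CC1=CC[C@@]2(C)CC[C@H](C(C)(C)Cl)[C@@]2(O)CC1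
F2 | step 13 | 8-methylidene 5,9-diol (overview numbering; 9-OH cis to 5-OH) | O[C@@H]1C[C@@]2(C)CC[C@H](C(C)C)[C@@]2(O)CCC1=C
F3 | step 13 | 8-methylidene 5-hydroxy 9-(4-methoxybenzoate) | COc1ccc(C(=O)O[C@@H]2C[C@@]3(C)CC[C@H](C(C)C)[C@@]3(O)CCC2=C)cc1
F4 | step 7 | (5S)-5-(2-hydroxypropan-2-yl)oxolan-2-one | CC(C)(O)[C@@H]1CCC(=O)O1
F5 | step 7 | (5S)-5-[2-(triethylsilyloxy)propan-2-yl]oxolan-2-one | CC[Si](CC)(CC)OC(C)(C)[C@@H]1CCC(=O)O1
F6 | step 7 | lithium enolate of F5 | [Li+].[O-]C1=CC[C@@H](C(C)(C)O[Si](CC)(CC)CC)O1
F7 | step 7 | (5S)-3-methyl-5-[2-(triethylsilyloxy)propan-2-yl]oxolan-2-one, mixture of C3 epimers | CC1C[C@@H](C(C)(C)O[Si](CC)(CC)CC)OC1=O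
F8 | step 7 | lithium enolate of F7 | [Li+].[O-]C1=C(C)C[C@@H](C(C)(C)O[Si](CC)(CC)CC)O1
F9 | step 7 | (3R,5S)-3-methyl-3-(4-methylpent-3-en-1-yl)-5-[2-(triethylsilyloxy)propan-2-yl]oxolan-2-one | C[C@@]1(CCC=C(C)C)C[C@@H](C(C)(C)O[Si](CC)(CC)CC)OC1=O
F10 | step 7 | (3R,5S)-5-(2-hydroxypropan-2-yl)-3-methyl-3-(4-methylpent-3-en-1-yl)oxolan-2-one | C[C@@]1(CCC=C(C)C)C[C@@H](C(C)(C)O)OC1=O
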